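**Retrosynthetic overview**
1. Locants: C1 = ring CH carrying the 2‑acetoxypropan‑2‑yl group (C15), then C2, C3=C4 (Z), C5, C6, C7–C8 oxirane, C9, C10 (OAc), C11=C12 (E), C13, C14.
2. Target ⇒ diol ⇒ macrocyclic sulfone: the 14‑membered ring is closed at C13–C14 by alkylating a C14 α‑sulfonyl carbanion with the C13 allylic bromide, and the sulfone is then removed.
3. Open chain ⇒ C4–C5 Negishi sp3–sp2 coupling of fragment A ((Z)‑vinyl iodide holding C1, C14, C15) with fragment B (alkylzinc holding the finished oxirane, C10 and the (E)‑enoate).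
4. Fragment A ⇒ pent‑4‑enal (organocatalytic α‑hydroxymethylation sets C1). Fragment B ⇒ ethyl 4‑chloro‑3‑oxobutanoate (ketoreductase sets C10; carboalumination gives E‑C7=C8; Wittig gives E‑C11=C12; Shi epoxidation sets C7/C8).
5. Ring order: oxirane first (step 18, acyclic stage), 14‑membered carbocycle second (step 23).

**Fragment A**

Step 1
Reactants: 1 pent-4-enal
Product: 3 (2S)-2-(hydroxymethyl)pent-4-enoic acid, via hydroxy aldehyde 2 (not isolated)
Conditions: 37% aq. CH2O (3 equiv), (R)-2-[diphenyl(trimethylsilyloxy)methyl]pyrrolidine (10 mol %), pH 7 phosphate buffer, toluene, rt; then NaClO2, NaH2PO4, 2-methylbut-2-ene, t-BuOH/H2O, 0 °C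
Reagents that add atoms: formaldehyde C=O; sodium chlorite [Na+].[O-]Cl=O
Why: Enamine-catalysed α-hydroxymethylation (a cross-aldol) in which the CPh2OSiMe3 group of the (R)-catalyst shields one face of the E-enamine so formaldehyde adds to the other and sets C1 as S, after which Pinnick oxidation in the same flask fixes the labile β-hydroxy aldehyde as the acid without touching the alkene.

Step 2
Reactants: 3 (2S)-2-(hydroxymethyl)pent-4-enoic acid
Product: 4 methyl (2S)-2-(hydroxymethyl)pent-4-enoate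
Conditions: MeOH, AcCl (5 mol %), rt
Reagents that add atoms: methanol CO
Why: Fischer esterification under dilute anhydrous HCl at room temperature does not enolise the α-carbon and leaves the alkene alone.

Step 3
Reactants: 4 methyl (2S)-2-(hydroxymethyl)pent-4-enoate
Product: 5 (2S)-3-methyl-2-(prop-2-en-1-yl)butane-1,3-diol
Conditions: MeMgBr (4.5 equiv), THF, 0 °C → rt; aq. NH4Cl
Reagents that add atoms: methylmagnesium bromide C[Mg]Br
Why: Double Grignard addition to the ester builds the C15 tertiary carbinol, and the neighbouring magnesium alkoxide suppresses enolisation so C1 is not epimerised.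

Step 4
Reactants: 5 (2S)-3-methyl-2-(prop-2-en-1-yl)butane-1,3-diol
Product: 6 (3R)-2-methyl-3-[(phenylsulfanyl)methyl]hex-5-en-2-ol
Conditions: PhSSPh, n-Bu3P, THF, rt
Reagents that add atoms: diphenyl disulfide c1ccc(SSc2ccccc2)cc1
Why: Hata redox condensation turns only the unhindered primary hydroxyl into the phenyl sulfide through its alkoxyphosphonium salt, and the stereocentre is untouched (the descriptor becomes R only because sulfur raises that arm's priority).

Step 5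
Reactants: 6 (3R)-2-methyl-3-[(phenylsulfanyl)methyl]hex-5-en-2-ol
Product: 7 (3R)-3-[(benzenesulfonyl)methyl]-2-methylhex-5-en-2-ol
Conditions: 30% H2O2, (NH4)6Mo7O24·4H2O (5 mol %), EtOH, 0 °C → rt
Reagents that add atoms: hydrogen peroxide OO
Why: Molybdate-catalysed peroxide oxidation takes the sulfide through the sulfoxide to the sulfone much faster than it attacks an unactivated terminal alkene.

Step 6
Reactants: 7 (3R)-3-[(benzenesulfonyl)methyl]-2-methylhex-5-en-2-ol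
Product: 8 {[(3R)-3-[(benzenesulfonyl)methyl]-2-methylhex-5-en-2-yl]oxy}triethylsilane
Conditions: Et3SiOTf, 2,6-lutidine, CH2Cl2, −78 → 0 °C
Reagents that add atoms: triethylsilyl trifluoromethanesulfonate CC[Si](CC)(CC)OS(=O)(=O)C(F)(F)F
Why: Silyl triflate silylation caps the hindered tertiary alcohol so it cannot form a lactol with the aldehyde made next or act as a nucleophile in the ring closure.

Step 7
Reactants: 8 {[(3R)-3-[(benzenesulfonyl)methyl]-2-methylhex-5-en-2-yl]oxy}triethylsilane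
Product: 10 (3R)-3-[(benzenesulfonyl)methyl]-4-methyl-4-[(triethylsilyl)oxy]pentanal, via ozonide 9 (not isolated)
Conditions: O3, CH2Cl2, −78 °C; then PPh3, −78 °C → rt
Reagents that add atoms: ozone [O-][O+]=O
Why: Ozonolysis with reductive work-up cleaves the only alkene to the C3 aldehyde, and sulfone and silyl ether are inert to ozone.

Step 8
Reactants: 10 (3R)-3-[(benzenesulfonyl)methyl]-4-methyl-4-[(triethylsilyl)oxy]pentanal
Product: 11 {[(3R,5Z)-3-[(benzenesulfonyl)methyl]-6-iodo-2-methylhept-5-en-2-yl]oxy}triethylsilane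
Conditions: [Ph3PEt]I, n-BuLi, THF, rt; I2, −78 °C; NaN(SiMe3)2, −20 °C; then 10, −78 → −20 °C
Reagents that add atoms: ethyltriphenylphosphonium iodide CC[P+](c1ccccc1)(c1ccccc1)c1ccccc1.[I-]; iodine II
Why: Stork–Zhao α-iodo Wittig olefination, in which the unstabilised α-iodo ylide reacts under kinetic control through the cis-oxaphosphetane to give the (Z)-2-iodoalkene with iodine cis to the chain.

**Fragment B**

Step 9
Reactants: 12 ethyl 4-chloro-3-oxobutanoate; 13 (4-methoxyphenyl)methanol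
Product: 14 ethyl 4-[(4-methoxyphenyl)methoxy]-3-oxobutanoate
Conditions: NaH (2.2 equiv), THF, 0 °C → rt; aq. HCl work-up
Reagents that add atoms: none
Why: Williamson etherification in which one equivalent of base masks the β-keto ester as its enolate so the alkoxide simply displaces the primary chloride.

Step 10
Reactants: 14 ethyl 4-[(4-methoxyphenyl)methoxy]-3-oxobutanoate
Product: 15 ethyl (3R)-3-hydroxy-4-[(4-methoxyphenyl)methoxy]butanoate
Conditions: ketoreductase (NADPH-dependent, R-selective variant), NADP+ (cat.), i-PrOH (10 vol %), KH2PO4/K2HPO4 buffer pH 7, 30 °C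
Reagents that add atoms: none
Why: Enzymatic asymmetric carbonyl reduction, in which the ketoreductase binds the β-keto ester in one orientation and delivers hydride from NADPH to a single face to set C10 as R (typically >99% ee for β-keto esters), with propan-2-ol regenerating the cofactor.

Step 11
Reactants: 15 ethyl (3R)-3-hydroxy-4-[(4-methoxyphenyl)methoxy]butanoate
Product: 16 ethyl (3R)-3-[(tert-butyldimethylsilyl)oxy]-4-[(4-methoxyphenyl)methoxy]butanoate
Conditions: t-BuMe2SiCl, imidazole, DMF, rt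
Reagents that add atoms: tert-butyldimethylsilyl chloride CC(C)(C)[Si](C)(C)Cl
Why: Imidazole-promoted silylation protects the secondary alcohol with a group that survives every later step up to fluoride treatment.

Step 12
Reactants: 16 ethyl (3R)-3-[(tert-butyldimethylsilyl)oxy]-4-[(4-methoxyphenyl)methoxy]butanoate
Product: 18 tert-butyl{[(2R)-1-[(4-methoxyphenyl)methoxy]pent-4-yn-2-yl]oxy}dimethylsilane, via aldehyde 17 (not isolated)
Conditions: iBu2AlH (1.1 equiv), CH2Cl2, −78 °C; then MeOH, K2CO3, dimethyl (1-diazo-2-oxopropyl)phosphonate, −78 °C → rt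
Reagents that add atoms: dimethyl (1-diazo-2-oxopropyl)phosphonate CC(=O)C(=[N+]=[N-])P(=O)(OC)OC
Why: Partial reduction of the β-silyloxy ester stops at the chelated hemiacetal, and the released aldehyde undergoes Ohira–Bestmann (Seyferth–Gilbert) homologation to the terminal alkyne under mild carbonate conditions that do not touch the C10 centre.

Step 13
Reactants: 18 tert-butyl{[(2R)-1-[(4-methoxyphenyl)methoxy]pent-4-yn-2-yl]oxy}dimethylsilane
Product: 21 (3E,6R)-6-[(tert-butyldimethylsilyl)oxy]-7-[(4-methoxyphenyl)methoxy]-4-methylhept-3-en-1-ol, via alkenylalane 19 (not isolated), via lithium aluminate 20 (not isolated)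
Conditions: AlMe3 (2 equiv), Cp2ZrCl2 (0.25 equiv), CH2Cl2, rt; volatiles removed; n-BuLi, hexane/THF, −78 °C; oxirane (3 equiv), −78 → 0 °C
Reagents that add atoms: trimethylaluminium C[Al](C)C; butyllithium [Li]CCCC (kept only in 20); oxirane C1CO1
Why: Negishi zirconium-catalysed carboalumination adds CH3 and Al syn across the terminal alkyne with aluminium on the terminal carbon, and the butyl ate complex then opens oxirane with retention to give the E-trisubstituted C7=C8 alkene already carrying C5 and C6.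

Step 14
Reactants: 21 (3E,6R)-6-[(tert-butyldimethylsilyl)oxy]-7-[(4-methoxyphenyl)methoxy]-4-methylhept-3-en-1-ol
Product: 22 {[(2R,4E)-7-bromo-1-[(4-methoxyphenyl)methoxy]-4-methylhept-4-en-2-yl]oxy}(tert-butyl)dimethylsilane
Conditions: CBr4, PPh3, CH2Cl2, 0 °C
Reagents that add atoms: tetrabromomethane BrC(Br)(Br)Br
Why: Appel bromination converts the primary alcohol into a bromide that tolerates the oxidation, olefination and dioxirane steps ahead, so no free hydroxyl is ever present next to the later oxirane.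

Step 15
Reactants: 22 {[(2R,4E)-7-bromo-1-[(4-methoxyphenyl)methoxy]-4-methylhept-4-en-2-yl]oxy}(tert-butyl)dimethylsilane
Product: 23 (2R,4E)-7-bromo-2-[(tert-butyldimethylsilyl)oxy]-4-methylhept-4-en-1-ol
Conditions: DDQ (1.3 equiv), CH2Cl2/pH 7 buffer (10:1), 0 °C
Reagents that add atoms: none
Why: Oxidative cleavage of the electron-rich 4-methoxybenzyl ether by hydride abstraction frees the C11 alcohol before any oxirane exists, so no epoxy alcohol cyclisation is possible.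

Step 16
Reactants: 23 (2R,4E)-7-bromo-2-[(tert-butyldimethylsilyl)oxy]-4-methylhept-4-en-1-ol
Product: 24 (2R,4E)-7-bromo-2-[(tert-butyldimethylsilyl)oxy]-4-methylhept-4-enal
Conditions: Dess–Martin periodinane, NaHCO3, CH2Cl2, 0 °C → rt
Reagents that add atoms: none
Why: Dess–Martin oxidation under buffered neutral conditions gives the α-silyloxy aldehyde without epimerising C10.

Step 17
Reactants: 24 (2R,4E)-7-bromo-2-[(tert-butyldimethylsilyl)oxy]-4-methylhept-4-enal
Product: 25 ethyl (2E,4R,6E)-9-bromo-4-[(tert-butyldimethylsilyl)oxy]-2,6-dimethylnona-2,6-dienoate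
Conditions: Ph3P=C(CH3)CO2Et (2 equiv), CH2Cl2, rt
Reagents that add atoms: ethyl 2-(triphenyl-λ5-phosphanylidene)propanoate CCOC(=O)C(C)=P(c1ccccc1)(c1ccccc1)c1ccccc1
Why: Wittig olefination with the stabilised α-methyl ylide is thermodynamically controlled and gives the E-trisubstituted C11=C12 enoate, with the ester carbon becoming C13.

Step 18
Reactants: 25 ethyl (2E,4R,6E)-9-bromo-4-[(tert-butyldimethylsilyl)oxy]-2,6-dimethylnona-2,6-dienoate
Product: 26 ethyl (2E,4R)-5-[(2R,3R)-3-(2-bromoethyl)-2-methyloxiran-2-yl]-4-[(tert-butyldimethylsilyl)oxy]-2-methylpent-2-enoate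
Conditions: 1,2:4,5-di-O-isopropylidene-β-D-erythro-hexo-2,3-diulo-2,6-pyranose (D-fructose-derived Shi ketone, 0.3 equiv), KHSO5 (as 2KHSO5·KHSO4·K2SO4), K2CO3, Bu4NHSO4, MeCN/CH2(OMe)2–aq. Na2B4O7 buffer, 0 °C
Reagents that add atoms: potassium peroxymonosulfate [K+].[O-]S(=O)(=O)OO
Why: Shi asymmetric epoxidation, in which the chiral dioxirane transfers oxygen through a spiro transition state to one face of the electron-rich E-trisubstituted alkene to set C7 and C8 as R,R under catalyst control, while the electron-poor enoate alkene does not react.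

Step 19
Reactants: 26 ethyl (2E,4R)-5-[(2R,3R)-3-(2-bromoethyl)-2-methyloxiran-2-yl]-4-[(tert-butyldimethylsilyl)oxy]-2-methylpent-2-enoate
Product: 27 ethyl (2E,4R)-4-[(tert-butyldimethylsilyl)oxy]-5-[(2R,3R)-3-(2-iodoethyl)-2-methyloxiran-2-yl]-2-methylpent-2-enoate
Conditions: NaI (5 equiv), NaHCO3, acetone, 40 °C
Reagents that add atoms: sodium iodide [Na+].[I-]
Why: Finkelstein exchange at the primary carbon, driven by precipitation of the bromide salt, gives the iodide needed for mild zinc insertion under neutral conditions that spare the oxirane.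

**Coupling, ring closure and end game**

Step 20
Reactants: 27 ethyl (2E,4R)-4-[(tert-butyldimethylsilyl)oxy]-5-[(2R,3R)-3-(2-iodoethyl)-2-methyloxiran-2-yl]-2-methylpent-2-enoate; 11 {[(3R,5Z)-3-[(benzenesulfonyl)methyl]-6-iodo-2-methylhept-5-en-2-yl]oxy}triethylsilane
Product: 29 ethyl (2E,4R)-5-{(2R,3R)-3-[(3Z,6R)-6-[(benzenesulfonyl)methyl]-3,7-dimethyl-7-[(triethylsilyl)oxy]oct-3-en-1-yl]-2-methyloxiran-2-yl}-4-[(tert-butyldimethylsilyl)oxy]-2-methylpent-2-enoate, via alkylzinc iodide 28 (not isolated)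
Conditions: Zn dust (activated with 5 mol % I2), DMA, rt → 40 °C; then 11, PdCl2(dppf) (5 mol %), THF/DMA, rt → 45 °C
Reagents that add atoms: zinc [Zn] (kept only in 28)
Why: Negishi coupling, in which zinc inserts into the primary C–I bond to give an alkylzinc iodide that tolerates ester, oxirane and silyl ether, and palladium-catalysed sp3–sp2 coupling with the vinyl iodide proceeds with retention to fix the Z-C3=C4 alkene.

Step 21
Reactants: 29 ethyl (2E,4R)-5-{(2R,3R)-3-[(3Z,6R)-6-[(benzenesulfonyl)methyl]-3,7-dimethyl-7-[(triethylsilyl)oxy]oct-3-en-1-yl]-2-methyloxiran-2-yl}-4-[(tert-butyldimethylsilyl)oxy]-2-methylpent-2-enoate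
Product: 30 (2E,4R)-5-{(2R,3R)-3-[(3Z,6R)-6-[(benzenesulfonyl)methyl]-3,7-dimethyl-7-[(triethylsilyl)oxy]oct-3-en-1-yl]-2-methyloxiran-2-yl}-4-[(tert-butyldimethylsilyl)oxy]-2-methylpent-2-en-1-ol
Conditions: iBu2AlH (2.5 equiv), CH2Cl2, −78 °C
Reagents that add atoms: none
Why: 1,2-Reduction of the enoate by the aluminium hydride at −78 °C gives the allylic alcohol, and the trisubstituted oxirane, sulfone and silyl ethers do not react at this temperature.

Step 22
Reactants: 30 (2E,4R)-5-{(2R,3R)-3-[(3Z,6R)-6-[(benzenesulfonyl)methyl]-3,7-dimethyl-7-[(triethylsilyl)oxy]oct-3-en-1-yl]-2-methyloxiran-2-yl}-4-[(tert-butyldimethylsilyl)oxy]-2-methylpent-2-en-1-ol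
Product: 32 (2R,3R)-3-[(3Z,6R)-6-[(benzenesulfonyl)methyl]-3,7-dimethyl-7-[(triethylsilyl)oxy]oct-3-en-1-yl]-2-[(2R,3E)-5-bromo-2-[(tert-butyldimethylsilyl)oxy]-4-methylpent-3-en-1-yl]-2-methyloxirane, via allylic mesylate 31 (not isolated)
Conditions: MeSO2Cl, Et3N, THF, −40 °C; then LiBr, THF, −40 → 0 °C
Reagents that add atoms: methanesulfonyl chloride CS(=O)(=O)Cl (kept only in 31); lithium bromide [Li+].[Br-]
Why: Mesylation followed by SN2 displacement with bromide gives the primary allylic bromide under non-acidic conditions that preserve the alkene geometry and the oxirane.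

Step 23
Reactants: 32 (2R,3R)-3-[(3Z,6R)-6-[(benzenesulfonyl)methyl]-3,7-dimethyl-7-[(triethylsilyl)oxy]oct-3-en-1-yl]-2-[(2R,3E)-5-bromo-2-[(tert-butyldimethylsilyl)oxy]-4-methylpent-3-en-1-yl]-2-methyloxirane
Product: 33 {[(1R,3R,4E,8R,10Z,14R)-7-(benzenesulfonyl)-1,5,11-trimethyl-8-{2-[(triethylsilyl)oxy]propan-2-yl}-15-oxabicyclo[12.1.0]pentadeca-4,10-dien-3-yl]oxy}(tert-butyl)dimethylsilane (both C7 epimers)
Conditions: LiN(iPr)2 (1.5 equiv), THF, −78 °C; 32 added over 6 h to 0.002 M; then → −20 °C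
Reagents that add atoms: none
Why: Intramolecular SN2 alkylation of the α-sulfonyl carbanion at C14 by the primary allylic bromide at C13 closes the 14-membered ring under high dilution, and the new sulfone-bearing centre forms as a mixture that is erased in the next step.

Step 24
Reactants: 33 {[(1R,3R,4E,8R,10Z,14R)-7-(benzenesulfonyl)-1,5,11-trimethyl-8-{2-[(triethylsilyl)oxy]propan-2-yl}-15-oxabicyclo[12.1.0]pentadeca-4,10-dien-3-yl]oxy}(tert-butyl)dimethylsilane
Product: 34 tert-butyl{[(1R,3R,4E,8R,10Z,14R)-1,5,11-trimethyl-8-{2-[(triethylsilyl)oxy]propan-2-yl}-15-oxabicyclo[12.1.0]pentadeca-4,10-dien-3-yl]oxy}dimethylsilane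
Conditions: Na/Hg (6% Na), Na2HPO4, MeOH/THF, −20 → 0 °C
Reagents that add atoms: none
Why: Reductive desulfonylation by single-electron transfer cleaves the C–S bond and protonates C14, and because the sulfone is not allylic no alkene migrates while oxirane and silyl ethers are inert in the buffered medium.

Step 25
Reactants: 34 tert-butyl{[(1R,3R,4E,8R,10Z,14R)-1,5,11-trimethyl-8-{2-[(triethylsilyl)oxy]propan-2-yl}-15-oxabicyclo[12.1.0]pentadeca-4,10-dien-3-yl]oxy}dimethylsilane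
Product: 35 (1R,3R,4E,8R,10Z,14R)-8-(2-hydroxypropan-2-yl)-1,5,11-trimethyl-15-oxabicyclo[12.1.0]pentadeca-4,10-dien-3-ol
Conditions: Bu4NF, THF, rt → 45 °C
Reagents that add atoms: none
Why: Fluoride-induced desilylation removes both silyl ethers under non-acidic conditions, and the C10 alkoxide cannot open the oxirane because that would need a 4-exo attack at a tertiary carbon or a 5-endo attack.

Step 26
Reactants: 35 (1R,3R,4E,8R,10Z,14R)-8-(2-hydroxypropan-2-yl)-1,5,11-trimethyl-15-oxabicyclo[12.1.0]pentadeca-4,10-dien-3-ol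
Product: 36 2-[(1R,3R,4E,8R,10Z,14R)-3-(acetyloxy)-1,5,11-trimethyl-15-oxabicyclo[12.1.0]pentadeca-4,10-dien-8-yl]propan-2-yl acetate
Conditions: Ac2O (excess), 4-(dimethylamino)pyridine, Et3N, CH2Cl2, rt → 40 °C
Reagents that add atoms: acetic anhydride CC(=O)OC(C)=O
Why: Nucleophile-catalysed acylation through the N-acetylpyridinium ion acetylates the secondary allylic alcohol quickly and the hindered tertiary alcohol on gentle warming, under basic conditions that leave the oxirane and both alkenes unchanged.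

**Compound list**

1 | pent-4-enal | C=CCCC=O | starting material
2 | (2S)-2-(hydroxymethyl)pent-4-enal | OC[C@@H](C=O)CC=C | intermediate
3 | (2S)-2-(hydroxymethyl)pent-4-enoic acid | OC[C@@H](C(O)=O)CC=C | intermediate
4 | methyl (2S)-2-(hydroxymethyl)pent-4-enoate | OC[C@@H](C(=O)OC)CC=C | intermediate
5 | (2S)-3-methyl-2-(prop-2-en-1-yl)butane-1,3-diol | OC[C@@H](C(C)(C)O)CC=C | intermediate
6 | (3R)-2-methyl-3-[(phenylsulfanyl)methyl]hex-5-en-2-ol | c1ccccc1SC[C@@H](C(C)(C)O)CC=C | intermediate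
7 | (3R)-3-[(benzenesulfonyl)methyl]-2-methylhex-5-en-2-ol | O=S(=O)(c1ccccc1)C[C@@H](C(C)(C)O)CC=C | intermediate
8 | {[(3R)-3-[(benzenesulfonyl)methyl]-2-methylhex-5-en-2-yl]oxy}triethylsilane | O=S(=O)(c1ccccc1)C[C@@H](C(C)(C)O[Si](CC)(CC)CC)CC=C | intermediate
9 | 3-{(2R)-2-[(benzenesulfonyl)methyl]-3-methyl-3-[(triethylsilyl)oxy]butyl}-1,2,4-trioxolane (ozonide, epimers at the ring carbon) | O=S(=O)(c1ccccc1)C[C@@H](C(C)(C)O[Si](CC)(CC)CC)CC1OCOO1 | intermediate
10 | (3R)-3-[(benzenesulfonyl)methyl]-4-methyl-4-[(triethylsilyl)oxy]pentanal | O=S(=O)(c1ccccc1)C[C@@H](C(C)(C)O[Si](CC)(CC)CC)CC=O | intermediate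
11 | {[(3R,5Z)-3-[(benzenesulfonyl)methyl]-6-iodo-2-methylhept-5-en-2-yl]oxy}triethylsilane | O=S(=O)(c1ccccc1)C[C@@H](C(C)(C)O[Si](CC)(CC)CC)C/C=C(/C)I | intermediate
12 | ethyl 4-chloro-3-oxobutanoate | CCOC(=O)CC(=O)CCl | starting material
13 | (4-methoxyphenyl)methanol | COc1ccc(CO)cc1 | starting material
14 | ethyl 4-[(4-methoxyphenyl)methoxy]-3-oxobutanoate | CCOC(=O)CC(=O)COCc1ccc(OC)cc1 | intermediate
15 | ethyl (3R)-3-hydroxy-4-[(4-methoxyphenyl)methoxy]butanoate | CCOC(=O)C[C@@H](O)COCc1ccc(OC)cc1 | intermediate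
16 | ethyl (3R)-3-[(tert-butyldimethylsilyl)oxy]-4-[(4-methoxyphenyl)methoxy]butanoate | CCOC(=O)C[C@@H](O[Si](C)(C)C(C)(C)C)COCc1ccc(OC)cc1 | intermediate
17 | (3R)-3-[(tert-butyldimethylsilyl)oxy]-4-[(4-methoxyphenyl)methoxy]butanal | O=CC[C@@H](O[Si](C)(C)C(C)(C)C)COCc1ccc(OC)cc1 | intermediate
18 | tert-butyl{[(2R)-1-[(4-methoxyphenyl)methoxy]pent-4-yn-2-yl]oxy}dimethylsilane | C#CC[C@@H](O[Si](C)(C)C(C)(C)C)COCc1ccc(OC)cc1 | intermediate
19 | [(1E,4R)-4-[(tert-butyldimethylsilyl)oxy]-5-[(4-methoxyphenyl)methoxy]-2-methylpent-1-en-1-yl]dimethylalumane | C[Al](C)/C=C(\C)C[C@@H](O[Si](C)(C)C(C)(C)C)COCc1ccc(OC)cc1 | intermediate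
20 | lithium butyl[(1E,4R)-4-[(tert-butyldimethylsilyl)oxy]-5-[(4-methoxyphenyl)methoxy]-2-methylpent-1-en-1-yl]dimethylaluminate | [Li+].CCCC[Al-](C)(C)/C=C(\C)C[C@@H](O[Si](C)(C)C(C)(C)C)COCc1ccc(OC)cc1 | intermediate
21 | (3E,6R)-6-[(tert-butyldimethylsilyl)oxy]-7-[(4-methoxyphenyl)methoxy]-4-methylhept-3-en-1-ol | OCC/C=C(\C)C[C@@H](O[Si](C)(C)C(C)(C)C)COCc1ccc(OC)cc1 | intermediate
22 | {[(2R,4E)-7-bromo-1-[(4-methoxyphenyl)methoxy]-4-methylhept-4-en-2-yl]oxy}(tert-butyl)dimethylsilane | BrCC/C=C(\C)C[C@@H](O[Si](C)(C)C(C)(C)C)COCc1ccc(OC)cc1 | intermediate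
23 | (2R,4E)-7-bromo-2-[(tert-butyldimethylsilyl)oxy]-4-methylhept-4-en-1-ol | BrCC/C=C(\C)C[C@@H](O[Si](C)(C)C(C)(C)C)CO | intermediate
24 | (2R,4E)-7-bromo-2-[(tert-butyldimethylsilyl)oxy]-4-methylhept-4-enal | BrCC/C=C(\C)C[C@@H](O[Si](C)(C)C(C)(C)C)C=O | intermediate
25 | ethyl (2E,4R,6E)-9-bromo-4-[(tert-butyldimethylsilyl)oxy]-2,6-dimethylnona-2,6-dienoate | BrCC/C=C(\C)C[C@@H](O[Si](C)(C)C(C)(C)C)/C=C(\C)C(=O)OCC | intermediate
26 | ethyl (2E,4R)-5-[(2R,3R)-3-(2-bromoethyl)-2-methyloxiran-2-yl]-4-[(tert-butyldimethylsilyl)oxy]-2-methylpent-2-enoate | BrCC[C@H]1O[C@]1(C)C[C@@H](O[Si](C)(C)C(C)(C)C)/C=C(\C)C(=O)OCC | intermediate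
27 | ethyl (2E,4R)-4-[(tert-butyldimethylsilyl)oxy]-5-[(2R,3R)-3-(2-iodoethyl)-2-methyloxiran-2-yl]-2-methylpent-2-enoate | ICC[C@H]1O[C@]1(C)C[C@@H](O[Si](C)(C)C(C)(C)C)/C=C(\C)C(=O)OCC | intermediate
28 | {2-[(2R,3R)-3-[(2R,3E)-2-[(tert-butyldimethylsilyl)oxy]-5-ethoxy-4-methyl-5-oxopent-3-en-1-yl]-3-methyloxiran-2-yl]ethyl}(iodo)zinc | I[Zn]CC[C@H]1O[C@]1(C)C[C@@H](O[Si](C)(C)C(C)(C)C)/C=C(\C)C(=O)OCC | intermediate
29 | ethyl (2E,4R)-5-{(2R,3R)-3-[(3Z,6R)-6-[(benzenesulfonyl)methyl]-3,7-dimethyl-7-[(triethylsilyl)oxy]oct-3-en-1-yl]-2-methyloxiran-2-yl}-4-[(tert-butyldimethylsilyl)oxy]-2-methylpent-2-enoate | O=S(=O)(c1ccccc1)C[C@@H](C(C)(C)O[Si](CC)(CC)CC)C/C=C(/C)CC[C@H]1O[C@]1(C)C[C@@H](O[Si](C)(C)C(C)(C)C)/C=C(\C)C(=O)OCC | intermediate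
30 | (2E,4R)-5-{(2R,3R)-3-[(3Z,6R)-6-[(benzenesulfonyl)methyl]-3,7-dimethyl-7-[(triethylsilyl)oxy]oct-3-en-1-yl]-2-methyloxiran-2-yl}-4-[(tert-butyldimethylsilyl)oxy]-2-methylpent-2-en-1-ol | O=S(=O)(c1ccccc1)C[C@@H](C(C)(C)O[Si](CC)(CC)CC)C/C=C(/C)CC[C@H]1O[C@]1(C)C[C@@H](O[Si](C)(C)C(C)(C)C)/C=C(\C)CO | intermediate
31 | (2E,4R)-5-{(2R,3R)-3-[(3Z,6R)-6-[(benzenesulfonyl)methyl]-3,7-dimethyl-7-[(triethylsilyl)oxy]oct-3-en-1-yl]-2-methyloxiran-2-yl}-4-[(tert-butyldimethylsilyl)oxy]-2-methylpent-2-en-1-yl methanesulfonate | O=S(=O)(c1ccccc1)C[C@@H](C(C)(C)O[Si](CC)(CC)CC)C/C=C(/C)CC[C@H]1O[C@]1(C)C[C@@H](O[Si](C)(C)C(C)(C)C)/C=C(\C)COS(C)(=O)=O | intermediate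
32 | (2R,3R)-3-[(3Z,6R)-6-[(benzenesulfonyl)methyl]-3,7-dimethyl-7-[(triethylsilyl)oxy]oct-3-en-1-yl]-2-[(2R,3E)-5-bromo-2-[(tert-butyldimethylsilyl)oxy]-4-methylpent-3-en-1-yl]-2-methyloxirane | O=S(=O)(c1ccccc1)C[C@@H](C(C)(C)O[Si](CC)(CC)CC)C/C=C(/C)CC[C@H]1O[C@]1(C)C[C@@H](O[Si](C)(C)C(C)(C)C)/C=C(\C)CBr | intermediate
33 | {[(1R,3R,4E,8R,10Z,14R)-7-(benzenesulfonyl)-1,5,11-trimethyl-8-{2-[(triethylsilyl)oxy]propan-2-yl}-15-oxabicyclo[12.1.0]pentadeca-4,10-dien-3-yl]oxy}(tert-butyl)dimethylsilane (both C7 epimers) | O=S(=O)(c1ccccc1)C3[C@@H](C(C)(C)O[Si](CC)(CC)CC)C/C=C(/C)CC[C@H]2O[C@]2(C)C[C@@H](O[Si](C)(C)C(C)(C)C)/C=C(\C)C3 | intermediate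
34 | tert-butyl{[(1R,3R,4E,8R,10Z,14R)-1,5,11-trimethyl-8-{2-[(triethylsilyl)oxy]propan-2-yl}-15-oxabicyclo[12.1.0]pentadeca-4,10-dien-3-yl]oxy}dimethylsilane | C1[C@@H](C(C)(C)O[Si](CC)(CC)CC)C/C=C(/C)CC[C@H]2O[C@]2(C)C[C@@H](O[Si](C)(C)C(C)(C)C)/C=C(\C)C1 | intermediate
35 | (1R,3R,4E,8R,10Z,14R)-8-(2-hydroxypropan-2-yl)-1,5,11-trimethyl-15-oxabicyclo[12.1.0]pentadeca-4,10-dien-3-ol | C1[C@@H](C(C)(C)O)C/C=C(/C)CC[C@H]2O[C@]2(C)C[C@@H](O)/C=C(\C)C1 | intermediate
36 | 2-[(1R,3R,4E,8R,10Z,14R)-3-(acetyloxy)-1,5,11-trimethyl-15-oxabicyclo[12.1.0]pentadeca-4,10-dien-8-yl]propan-2-yl acetate | CC(=O)O[C@H]1/C=C(\C)CC[C@@H](C(C)(C)OC(C)=O)C/C=C(/C)CC[C@H]2O[C@]2(C)C1 | target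

**Step count and risks**

Total step count: 26. Longest linear sequence: 18 steps (steps 9–19, then 20–26); the fragment A branch is 15 steps (1–8, then 20–26).

The three steps most likely to fail are steps 8, 20 and 23.

Step 8 is at risk because the α-iodo ylide olefination often gives moderate yield and an imperfect Z:E ratio. The fallback sets out from aldehyde 10. Corey–Fuchs dibromo-olefination (CBr4, PPh3, CH2Cl2, 0 °C) gives {[(3R)-3-[(benzenesulfonyl)methyl]-6,6-dibromo-2-methylhex-5-en-2-yl]oxy}triethylsilane F1. Palladium-catalysed trans-selective monomethylation (MeZnCl, PdCl2(DPEphos), THF, 0 °C) replaces only the bromide trans to the chain and gives the (Z)-vinyl bromide {[(3R,5Z)-3-[(benzenesulfonyl)methyl]-6-bromo-2-methylhept-5-en-2-yl]oxy}triethylsilane F2. F2 then takes the place of 11 in the coupling with alkylzinc 28 (Pd(P(t-Bu)3)2 to keep the geometry), and the route is rejoined at 29.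

Step 20 is at risk because zinc insertion next to a trisubstituted oxirane may be sluggish or the zinc halide may damage the oxirane. The fallback reverses the polarity of the partners and sets out from vinyl iodide 11 and bromide 26. Miyaura borylation of 11 (B2pin2, PdCl2(dppf), KOPh, toluene, 50 °C) gives the alkenylboronate 2-[(2E,5R)-5-[(benzenesulfonyl)methyl]-6-methyl-6-[(triethylsilyl)oxy]hept-2-en-2-yl]-4,4,5,5-tetramethyl-1,3,2-dioxaborolane F3, with the same alkene geometry as 11 (the descriptor is E only because boron ranks below carbon). Alkyl–alkenyl Suzuki–Miyaura coupling of F3 with the primary bromide 26 (Pd(OAc)2, P(t-Bu)2Me, K3PO4, t-amyl alcohol, rt) needs no organozinc and returns to the route at 29.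

Step 23 is at risk because the carbanion sits next to a branched carbon and ring closure competes with oligomerisation and elimination. The fallback forms the two fragment-joining bonds in the opposite order and closes the ring by palladium-catalysed coupling; it sets out from 27 and 11. Reduction of 27 with iBu2AlH (CH2Cl2, −78 °C) gives (2E,4R)-4-[(tert-butyldimethylsilyl)oxy]-5-[(2R,3R)-3-(2-iodoethyl)-2-methyloxiran-2-yl]-2-methylpent-2-en-1-ol F4. MeSO2Cl/Et3N gives its methanesulfonate F5, and LiBr gives (2R,3R)-2-[(2R,3E)-5-bromo-2-[(tert-butyldimethylsilyl)oxy]-4-methylpent-3-en-1-yl]-3-(2-iodoethyl)-2-methyloxirane F6. Sulfone 11 is lithiated (LiN(iPr)2, THF, −78 °C) and alkylated intermolecularly at the allylic bromide of F6, which is far more reactive than the primary iodide, to give the open-chain bis-iodide (2R,3R)-2-[(2R,3E,7R,9Z)-6-(benzenesulfonyl)-2-[(tert-butyldimethylsilyl)oxy]-10-iodo-4-methyl-7-{2-[(triethylsilyl)oxy]propan-2-yl}undeca-3,9-dien-1-yl]-3-(2-iodoethyl)-2-methyloxirane F7. Zinc inserts only into the alkyl iodide to give the alkylzinc iodide of F7, iodo{2-[(2R,3R)-3-[(2R,3E,7R,9Z)-6-(benzenesulfonyl)-2-[(tert-butyldimethylsilyl)oxy]-10-iodo-4-methyl-7-{2-[(triethylsilyl)oxy]propan-2-yl}undeca-3,9-dien-1-yl]-3-methyloxiran-2-yl]ethyl}zinc F8, which is not isolated. Intramolecular Negishi coupling onto the (Z)-vinyl iodide (Pd(PPh3)4, THF/DMA, 0.002 M) then delivers macrocyclic sulfone 33.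

**Further compounds**

F1 | step 8 | {[(3R)-3-[(benzenesulfonyl)methyl]-6,6-dibromo-2-methylhex-5-en-2-yl]oxy}triethylsilane | O=S(=O)(c1ccccc1)C[C@@H](C(C)(C)O[Si](CC)(CC)CC)CC=C(Br)Br
F2 | step 8 | {[(3R,5Z)-3-[(benzenesulfonyl)methyl]-6-bromo-2-methylhept-5-en-2-yl]oxy}triethylsilane | O=S(=O)(c1ccccc1)C[C@@H](C(C)(C)O[Si](CC)(CC)CC)C/C=C(/C)Br
F3 | step 20 | 2-[(2E,5R)-5-[(benzenesulfonyl)methyl]-6-methyl-6-[(triethylsilyl)oxy]hept-2-en-2-yl]-4,4,5,5-tetramethyl-1,3,2-dioxaborolane | O=S(=O)(c1ccccc1)C[C@@H](C(C)(C)O[Si](CC)(CC)CC)C/C=C(/C)B1OC(C)(C)C(C)(C)O1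
F4 | step 23 | (2E,4R)-4-[(tert-butyldimethylsilyl)oxy]-5-[(2R,3R)-3-(2-iodoethyl)-2-methyloxiran-2-yl]-2-methylpent-2-en-1-ol | ICC[C@H]1O[C@]1(C)C[C@@H](O[Si](C)(C)C(C)(C)C)/C=C(\C)CO
F5 | step 23 | (2E,4R)-4-[(tert-butyldimethylsilyl)oxy]-5-[(2R,3R)-3-(2-iodoethyl)-2-methyloxiran-2-yl]-2-methylpent-2-en-1-yl methanesulfonate | ICC[C@H]1O[C@]1(C)C[C@@H](O[Si](C)(C)C(C)(C)C)/C=C(\C)COS(C)(=O)=O
F6 | step 23 | (2R,3R)-2-[(2R,3E)-5-bromo-2-[(tert-butyldimethylsilyl)oxy]-4-methylpent-3-en-1-yl]-3-(2-iodoethyl)-2-methyloxirane | ICC[C@H]1O[C@]1(C)C[C@@H](O[Si](C)(C)C(C)(C)C)/C=C(\C)CBr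
F7 | step 23 | (2R,3R)-2-[(2R,3E,7R,9Z)-6-(benzenesulfonyl)-2-[(tert-butyldimethylsilyl)oxy]-10-iodo-4-methyl-7-{2-[(triethylsilyl)oxy]propan-2-yl}undeca-3,9-dien-1-yl]-3-(2-iodoethyl)-2-methyloxirane (both C6 epimers) | O=S(=O)(c1ccccc1)C(C/C(C)=C/[C@H](O[Si](C)(C)C(C)(C)C)C[C@@]2(C)O[C@@H]2CCI)[C@@H](C(C)(C)O[Si](CC)(CC)CC)C/C=C(/C)I
F8 | step 23 | iodo{2-[(2R,3R)-3-[(2R,3E,7R,9Z)-6-(benzenesulfonyl)-2-[(tert-butyldimethylsilyl)oxy]-10-iodo-4-methyl-7-{2-[(triethylsilyl)oxy]propan-2-yl}undeca-3,9-dien-1-yl]-3-methyloxiran-2-yl]ethyl}zinc | O=S(=O)(c1ccccc1)C(C/C(C)=C/[C@H](O[Si](C)(C)C(C)(C)C)C[C@@]2(C)O[C@@H]2CC[Zn]I)[C@@H](C(C)(C)O[Si](CC)(CC)CC)C/C=C(/C)I
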